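The ten-membered carbocycle is closed by ring-closing metathesis between a C5 vinyl group and a C4 isopropenyl group that hang from the two cis arms of a 2,5-disubstituted oxolane (ring O–C7–C8–C9–C10). Because the oxolane bridge (C7–O–C10) already holds C6 and C1 on one face, one step closes both the nine-membered oxacycle and the ten-membered carbocycle, and the ring size enforces the Z alkene that carries the cis H-5/CH3-15 relation of the oxirane. The diene is built from (S)-lactic acid, acrolein and a 2-bromoallyl ether; afterwards the C6 hydroxyl directs the epoxidation and an oxidative lactonisation closes the spiro-lactone.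

Key step: step 11

Atom labels used throughout: C1 ketone carbon, C2, C3, C4 (bears methyl C15), C5, C6 (bears the lactone oxygen), C7 (spiro carbon), C8 (bears the ester oxygen), C9, C10 (bears methyl C14), C11, C12 (lactone carbonyl), C13 (exocyclic methylene).
Assumption 1: the sense of induction in the zinc–ProPhenol alkynylation (step 4) is assigned by analogy; the ligand antipode that gives the 6R carbinol is used and is written here as (S,S).
Assumption 2: the facial sense of the Shi epoxidation (step 9) follows the usual spiro transition-state model, which calls for the enantiomer of the common D-fructose-derived ketone.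

Step 1
Reactants: 1 (S)-lactic acid; 2 pivalaldehyde
Product: 3 (2S,5S)-2-tert-butyl-5-methyl-1,3-dioxolan-4-one
Conditions: p-TsOH·H2O (cat.), H2SO4 (cat.), pentane, reflux, Dean–Stark; crystallisation from pentane at −78 °C
Reagents that add atoms: pivalaldehyde (2), CC(C)(C)C=O
Why: Acid-catalysed acetalisation of the α-hydroxy acid (1,3-dioxolan-4-one formation) should favour the cis isomer with tert-butyl and methyl on one face, which is purified by crystallisation while the lactic acid centre stays untouched.

Step 2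
Reactants: 3 (2S,5S)-2-tert-butyl-5-methyl-1,3-dioxolan-4-one; 4 propargyl bromide
Product: 5 (2S,5R)-2-tert-butyl-5-methyl-5-(prop-2-yn-1-yl)-1,3-dioxolan-4-one
Conditions: LiN(i-Pr)2, THF, −78 °C; then 4, −78 to −30 °C
Reagents that add atoms: propargyl bromide (4), C#CCBr
Why: Enolate alkylation of a lactic acid-derived dioxolanone (self-regeneration of stereocentres) brings the propargyl group in anti to the tert-butyl group, so it replaces the former hydrogen with retention and sets C10.

Step 3
Reactants: 5 (2S,5R)-2-tert-butyl-5-methyl-5-(prop-2-yn-1-yl)-1,3-dioxolan-4-one; 6 N,O-dimethylhydroxylamine hydrochloride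
Product: 7 (2R)-2-hydroxy-N-methoxy-N,2-dimethylpent-4-ynamide
Conditions: 6, i-PrMgCl, THF, −20 to 0 °C
Reagents that add atoms: N,O-dimethylhydroxylamine hydrochloride (6), CNOC.Cl
Why: Weinreb amide formation by aminolysis of the acylal-type lactone with the chloromagnesium amide; the expelled hemiacetal alkoxide collapses to pivalaldehyde and frees the tertiary alcohol without touching C10.

Step 4
Reactants: 7 (2R)-2-hydroxy-N-methoxy-N,2-dimethylpent-4-ynamide; 8 acrolein
Product: 9 (2R,6R)-2,6-dihydroxy-N-methoxy-N,2-dimethyloct-7-en-4-ynamide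
Conditions: ZnMe2, (S,S)-ProPhenol (20 mol%), Ph3P=O (40 mol%), toluene, 0 °C; then 8, 0 °C to rt
Reagents that add atoms: acrolein (8), C=CC=O
Why: Zinc–ProPhenol-catalysed enantioselective alkynylation of an enal, in which the zinc alkynylide adds to acrolein inside the dinuclear zinc pocket of the ligand and so sets C6, while the Weinreb amide is inert to alkylzinc species.

Step 5
Reactants: 9 (2R,6R)-2,6-dihydroxy-N-methoxy-N,2-dimethyloct-7-en-4-ynamide; 10 tributyltin hydride
Product: 11 (2R,4Z,6R)-2,6-dihydroxy-N-methoxy-N,2-dimethyl-5-(tributylstannyl)octa-4,7-dienamide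
Conditions: [Cp*RuCl]4 (2.5 mol%), Bu3SnH, CH2Cl2, rt
Reagents that add atoms: tributyltin hydride (10), CCCC[SnH](CCCC)CCCC
Why: Hydroxyl-directed ruthenium-catalysed trans-hydrostannation, in which hydrogen bonding of the propargylic C6 hydroxyl to the chloride ligand steers tin to C7 and hydrogen adds anti at C8, fixing tin cis to C9.

Step 6
Reactants: 12 2-bromoprop-2-en-1-ol; 13 tert-butyldimethylsilyl chloride
Product: 14 [(2-bromoprop-2-en-1-yl)oxy](tert-butyl)dimethylsilane
Conditions: imidazole, CH2Cl2, 0 °C to rt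
Reagents that add atoms: tert-butyldimethylsilyl chloride (13), CC(C)(C)[Si](C)(C)Cl
Why: Imidazole-mediated O-silylation of a primary allylic alcohol.

Step 7
Reactants: 11 (2R,4Z,6R)-2,6-dihydroxy-N-methoxy-N,2-dimethyl-5-(tributylstannyl)octa-4,7-dienamide; 14 [(2-bromoprop-2-en-1-yl)oxy](tert-butyl)dimethylsilane
Product: 15 (2R,4E,6R)-5-[3-(tert-butyldimethylsilyloxy)prop-1-en-2-yl]-2,6-dihydroxy-N-methoxy-N,2-dimethylocta-4,7-dienamide
Conditions: Pd(PPh3)4 (10 mol%), Cu(O2CC4H3S) (copper thiophene-2-carboxylate), [NBu4][Ph2PO2], DMF, rt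
Reagents that add atoms: bromide 14, C=C(Br)CO[Si](C)(C)C(C)(C)C
Why: Copper-assisted Stille–Migita cross-coupling under fluoride-free conditions proceeds with retention at the alkenyl tin carbon, so C11 ends up cis to C9 in the 2-substituted diene.

Step 8
Reactants: 15 (2R,4E,6R)-5-[3-(tert-butyldimethylsilyloxy)prop-1-en-2-yl]-2,6-dihydroxy-N-methoxy-N,2-dimethylocta-4,7-dienamide; 16 chlorotriethylsilane
Product: 17 (2R,4E,6R)-5-[3-(tert-butyldimethylsilyloxy)prop-1-en-2-yl]-2-hydroxy-N-methoxy-N,2-dimethyl-6-(triethylsilyloxy)octa-4,7-dienamide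
Conditions: Et3SiCl, imidazole, CH2Cl2, 0 °C
Reagents that add atoms: chlorotriethylsilane (16), CC[Si](CC)(CC)Cl
Why: Silylation of the secondary allylic C6 alcohol, the tertiary C10 alcohol next to the amide being too hindered to react.

Step 9
Reactants: 17 (2R,4E,6R)-5-[3-(tert-butyldimethylsilyloxy)prop-1-en-2-yl]-2-hydroxy-N-methoxy-N,2-dimethyl-6-(triethylsilyloxy)octa-4,7-dienamide; 18 potassium peroxymonosulfate
Product: 20 (2R,4S,5S)-5-[3-(tert-butyldimethylsilyloxy)prop-1-en-2-yl]-4-hydroxy-N-methoxy-N,2-dimethyl-5-[(1R)-1-(triethylsilyloxy)prop-2-en-1-yl]oxolane-2-carboxamide, via vinyl epoxide 19 (not isolated)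
Conditions: ent-Shi ketone (L-fructose-derived ketone catalyst, 30 mol%), KHSO5 (Oxone), K2CO3, Bu4NHSO4, Na2B4O7 buffer, MeCN–CH2(OMe)2–H2O, 0 °C; extractive work-up; then CSA (10 mol%), CH2Cl2, 0 °C
Reagents that add atoms: potassium peroxymonosulfate (18), [K+].[O-]S(=O)(=O)OO
Why: Shi epoxidation (chiral dioxirane, spiro transition state) should oxidise only the electron-rich trisubstituted C7=C8 bond from the face fixed by the catalyst, and acid then triggers a 5-endo hydroxy–vinyl-epoxide opening by the C10 hydroxyl at the allylic tertiary C7 with inversion, which sets C7 and C8 and closes the oxolane.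

Step 10
Reactants: 20 oxolane Weinreb amide; 21 4-bromo-2-methylbut-1-ene
Product: 23 1-[(2R,4S,5S)-5-[3-(tert-butyldimethylsilyloxy)prop-1-en-2-yl]-4-hydroxy-2-methyl-5-[(1R)-1-(triethylsilyloxy)prop-2-en-1-yl]oxolan-2-yl]-4-methylpent-4-en-1-one, via Grignard reagent 22 (not isolated)
Conditions: 21, Mg, THF, rt (3 equiv of 22); then 20, THF, 0 °C to rt; aq. NH4Cl
Reagents that add atoms: 4-bromo-2-methylbut-1-ene (21), C=C(C)CCBr, used as its Grignard reagent 22, C=C(C)CC[Mg]Br
Why: Weinreb ketone synthesis, in which the magnesium chelate of the tetrahedral intermediate stops the addition at the ketone stage and the first equivalent of Grignard reagent only deprotonates the C8 hydroxyl.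

Step 11
Reactants: 23 oxolane diene ketone
Product: 24 (1R,5Z,7R,8S,9S)-8-[3-(tert-butyldimethylsilyloxy)prop-1-en-2-yl]-9-hydroxy-1,5-dimethyl-7-(triethylsilyloxy)-11-oxabicyclo[6.2.1]undec-5-en-2-one (C4=C5 Z; 6R,7S,8S,10R by the atom labels)
Conditions: second-generation Hoveyda–Grubbs catalyst, RuCl2(H2IMes)(=CH-C6H4-2-O-i-Pr) (10–15 mol%), 1,4-benzoquinone (cat.), toluene (1 mM), 80 °C
Reagents that add atoms: none
Why: Ring-closing olefin metathesis: the ruthenium alkylidene loads on the monosubstituted C5 vinyl group, undergoes cycloaddition and cycloreversion with the 1,1-disubstituted C4 alkene and expels ethylene, which makes the C4=C5 bond. The closest known reaction type is the RCM of cis-2,5-disubstituted oxolane dienes to Z-trisubstituted oxonenes, which gives 11-oxabicyclo[6.2.1]undecene cores. This one bond closes two rings at once by metathesis, the nine-membered oxacycle (O, C7, C6, C5, C4, C3, C2, C1, C10) and the ten-membered carbocycle, on a chain that the oxolane already holds in a cis, bridging arrangement. No stereocentre is formed; the new element is the alkene geometry, and the nine-membered ring allows only the Z isomer, which carries the cis relation of H-5 and CH3-15 needed in the oxirane. The step needs intramolecular closure to win over dimerisation and the catalyst to ignore the 2-substituted allyl silyl ether alkene on C7; high dilution, the two arms on one oxolane face and the fact that this alkene could only close a cyclobutene or a tetrasubstituted ring alkene secure that. The methacrylate is put on only afterwards so that no competing enoate metathesis to a seven-membered lactone can occur.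

Step 12
Reactants: 24 bicyclic Z-alkene; 25 methacrylic anhydride
Product: 26 (1R,5Z,7R,8S,9S)-8-[3-(tert-butyldimethylsilyloxy)prop-1-en-2-yl]-1,5-dimethyl-2-oxo-7-(triethylsilyloxy)-11-oxabicyclo[6.2.1]undec-5-en-9-yl 2-methylprop-2-enoate
Conditions: methacrylic anhydride, Et3N, DMAP (cat.), CH2Cl2, 0 °C to rt
Reagents that add atoms: methacrylic anhydride (25), C=C(C)C(=O)OC(=O)C(C)=C
Why: DMAP-catalysed acylation of the only free hydroxyl (C8), with retention at C8 because the C–O bond is not broken.

Step 13
Reactants: 26 C8 methacrylate with C6 triethylsilyl ether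
Product: 27 (1R,5Z,7R,8R,9S)-8-[3-(tert-butyldimethylsilyloxy)prop-1-en-2-yl]-7-hydroxy-1,5-dimethyl-2-oxo-11-oxabicyclo[6.2.1]undec-5-en-9-yl 2-methylprop-2-enoate (C7 unchanged in space; its descriptor changes only through CIP priority)
Conditions: PPTS (cat.), MeOH–CH2Cl2, 0 °C
Reagents that add atoms: none
Why: Acid-catalysed methanolysis (selective desilylation) removes the secondary triethylsilyl ether much faster than the primary tert-butyldimethylsilyl ether.

Step 14
Reactants: 27 C6 allylic alcohol; 28 tert-butyl hydroperoxide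
Product: 29 epoxy alcohol: 27 with a 4,5-oxirane on the face syn to the C6 hydroxyl (4R,5S; C6, C7, C8 and C10 as in the target)
Conditions: VO(acac)2 (5 mol%), t-BuOOH, CH2Cl2, 0 °C to rt
Reagents that add atoms: tert-butyl hydroperoxide (28), CC(C)(C)OO
Why: Vanadium-catalysed hydroxyl-directed epoxidation, in which the C6 alkoxide binds the vanadium alkylperoxide and delivers oxygen to the syn face of the Z alkene (the cis-epoxy alcohol mode of medium-ring Z-cycloalkenols), which sets C4 and C5 and leaves the unbound 1,1-disubstituted and enoate alkenes alone.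

Step 15
Reactants: 29 epoxy alcohol with C12 silyl ether
Product: 30 epoxy diol: 29 with a free C12 hydroxyl (4R,5S; C6, C7, C8 and C10 as in the target)
Conditions: Bu4NF, AcOH (1:1), THF, 0 °C to rt
Reagents that add atoms: none
Why: Fluoride-mediated desilylation, buffered with acetic acid so that the epoxy alcohol does not undergo Payne rearrangement and the methacrylate does not migrate.

Step 16
Reactants: 30 epoxy diol
Product: 33 target CNP0241021.1 (4R,5S,6R,7S,8S,10R), via enal 31 (not isolated), via lactol 32 (not isolated)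
Conditions: TEMPO (20 mol%), PhI(OAc)2, CH2Cl2, rt
Reagents that add atoms: none
Why: Oxidative lactonisation of a 1,4-diol with TEMPO/PhI(OAc)2, in which the primary allylic alcohol is oxidised to the enal, the C6 hydroxyl closes the lactol and a second oxidation gives the α-methylene-γ-butyrolactone, the secondary alcohol being oxidised far more slowly.

Compound list
1 | (S)-lactic acid | C[C@H](O)C(=O)O | starting material
2 | pivalaldehyde | CC(C)(C)C=O | starting material
3 | (2S,5S)-2-tert-butyl-5-methyl-1,3-dioxolan-4-one | C[C@@H]1O[C@H](C(C)(C)C)OC1=O | intermediate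
4 | propargyl bromide | C#CCBr | starting material
5 | (2S,5R)-2-tert-butyl-5-methyl-5-(prop-2-yn-1-yl)-1,3-dioxolan-4-one | C[C@]1(CC#C)O[C@H](C(C)(C)C)OC1=O | intermediate
6 | N,O-dimethylhydroxylamine hydrochloride | CNOC.Cl | starting material
7 | (2R)-2-hydroxy-N-methoxy-N,2-dimethylpent-4-ynamide | C#CC[C@@](C)(O)C(=O)N(C)OC | intermediate
8 | acrolein | C=CC=O | starting material
9 | (2R,6R)-2,6-dihydroxy-N-methoxy-N,2-dimethyloct-7-en-4-ynamide | C=C[C@@H](O)C#CC[C@@](C)(O)C(=O)N(C)OC | intermediate
10 | tributyltin hydride | CCCC[SnH](CCCC)CCCC | starting material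
11 | (2R,4Z,6R)-2,6-dihydroxy-N-methoxy-N,2-dimethyl-5-(tributylstannyl)octa-4,7-dienamide | C=C[C@@H](O)/C([Sn](CCCC)(CCCC)CCCC)=C/C[C@@](C)(O)C(=O)N(C)OC | intermediate
12 | 2-bromoprop-2-en-1-ol | OCC(Br)=C | starting material
13 | tert-butyldimethylsilyl chloride | CC(C)(C)[Si](C)(C)Cl | starting material
14 | [(2-bromoprop-2-en-1-yl)oxy](tert-butyl)dimethylsilane | C=C(Br)CO[Si](C)(C)C(C)(C)C | intermediate
15 | (2R,4E,6R)-5-[3-(tert-butyldimethylsilyloxy)prop-1-en-2-yl]-2,6-dihydroxy-N-methoxy-N,2-dimethylocta-4,7-dienamide | C=C[C@@H](O)/C(C(=C)CO[Si](C)(C)C(C)(C)C)=C/C[C@@](C)(O)C(=O)N(C)OC | intermediate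
16 | chlorotriethylsilane | CC[Si](CC)(CC)Cl | starting material
17 | (2R,4E,6R)-5-[3-(tert-butyldimethylsilyloxy)prop-1-en-2-yl]-2-hydroxy-N-methoxy-N,2-dimethyl-6-(triethylsilyloxy)octa-4,7-dienamide | C=C[C@@H](O[Si](CC)(CC)CC)/C(C(=C)CO[Si](C)(C)C(C)(C)C)=C/C[C@@](C)(O)C(=O)N(C)OC | intermediate
18 | potassium peroxymonosulfate (active component of Oxone) | [K+].[O-]S(=O)(=O)OO | starting material
19 | (2R)-3-[(2S,3R)-3-[3-(tert-butyldimethylsilyloxy)prop-1-en-2-yl]-3-[(1R)-1-(triethylsilyloxy)prop-2-en-1-yl]oxiran-2-yl]-2-hydroxy-N-methoxy-N,2-dimethylpropanamide (not isolated) | C=C[C@@H](O[Si](CC)(CC)CC)[C@]1(C(=C)CO[Si](C)(C)C(C)(C)C)O[C@H]1C[C@@](C)(O)C(=O)N(C)OC | intermediate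
20 | (2R,4S,5S)-5-[3-(tert-butyldimethylsilyloxy)prop-1-en-2-yl]-4-hydroxy-N-methoxy-N,2-dimethyl-5-[(1R)-1-(triethylsilyloxy)prop-2-en-1-yl]oxolane-2-carboxamide | C=C[C@@H](O[Si](CC)(CC)CC)[C@@]1(C(=C)CO[Si](C)(C)C(C)(C)C)O[C@](C)(C[C@@H]1O)C(=O)N(C)OC | intermediate
21 | 4-bromo-2-methylbut-1-ene | C=C(C)CCBr | starting material
22 | (3-methylbut-3-en-1-yl)magnesium bromide (not isolated) | C=C(C)CC[Mg]Br | intermediate
23 | 1-[(2R,4S,5S)-5-[3-(tert-butyldimethylsilyloxy)prop-1-en-2-yl]-4-hydroxy-2-methyl-5-[(1R)-1-(triethylsilyloxy)prop-2-en-1-yl]oxolan-2-yl]-4-methylpent-4-en-1-one | C=C[C@@H](O[Si](CC)(CC)CC)[C@@]1(C(=C)CO[Si](C)(C)C(C)(C)C)O[C@](C)(C[C@@H]1O)C(=O)CCC(C)=C | intermediate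
24 | (1R,5Z,7R,8S,9S)-8-[3-(tert-butyldimethylsilyloxy)prop-1-en-2-yl]-9-hydroxy-1,5-dimethyl-7-(triethylsilyloxy)-11-oxabicyclo[6.2.1]undec-5-en-2-one | O[C@H]1C[C@@]2(C)O[C@]1(C(=C)CO[Si](C)(C)C(C)(C)C)[C@H](O[Si](CC)(CC)CC)/C=C(C)\CCC2=O | intermediate
25 | methacrylic anhydride | C=C(C)C(=O)OC(=O)C(C)=C | starting material
26 | (1R,5Z,7R,8S,9S)-8-[3-(tert-butyldimethylsilyloxy)prop-1-en-2-yl]-1,5-dimethyl-2-oxo-7-(triethylsilyloxy)-11-oxabicyclo[6.2.1]undec-5-en-9-yl 2-methylprop-2-enoate | C=C(C)C(=O)O[C@H]1C[C@@]2(C)O[C@]1(C(=C)CO[Si](C)(C)C(C)(C)C)[C@H](O[Si](CC)(CC)CC)/C=C(C)\CCC2=O | intermediate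
27 | (1R,5Z,7R,8R,9S)-8-[3-(tert-butyldimethylsilyloxy)prop-1-en-2-yl]-7-hydroxy-1,5-dimethyl-2-oxo-11-oxabicyclo[6.2.1]undec-5-en-9-yl 2-methylprop-2-enoate | C=C(C)C(=O)O[C@H]1C[C@@]2(C)O[C@]1(C(=C)CO[Si](C)(C)C(C)(C)C)[C@H](O)/C=C(C)\CCC2=O | intermediate
28 | tert-butyl hydroperoxide | CC(C)(C)OO | starting material
29 | epoxy alcohol: C8 methacrylate, C6 hydroxyl, 4,5-oxirane syn to the C6 hydroxyl (4R,5S), C12 tert-butyldimethylsilyl ether, C1 ketone | C=C(C)C(=O)O[C@H]1C[C@@]2(C)O[C@]1(C(=C)CO[Si](C)(C)C(C)(C)C)[C@H](O)[C@@H]1O[C@]1(C)CCC2=O | intermediate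
30 | epoxy diol: 29 with a free C12 hydroxyl | C=C(C)C(=O)O[C@H]1C[C@@]2(C)O[C@]1(C(=C)CO)[C@H](O)[C@@H]1O[C@]1(C)CCC2=O | intermediate
31 | enal: 30 with C12 as aldehyde (not isolated) | C=C(C)C(=O)O[C@H]1C[C@@]2(C)O[C@]1(C(=C)C=O)[C@H](O)[C@@H]1O[C@]1(C)CCC2=O | intermediate
32 | lactol: target with C12 as hemiacetal carbon (either C12 epimer; not isolated) | C=C(C)C(=O)O[C@H]1C[C@@]2(C)O[C@@]13C(=C)C(O)O[C@@H]3[C@@H]1O[C@]1(C)CCC2=O | intermediate
33 | CNP0241021.1 (4R,5S,6R,7S,8S,10R by the atom labels) | C=C(C)C(=O)O[C@H]1C[C@@]2(C)O[C@@]13C(=C)C(=O)O[C@@H]3[C@@H]1O[C@]1(C)CCC2=O | target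

Total step count: 16. Longest linear sequence: 15 steps (steps 1–5 and 7–16; step 6 is a side branch).

Steps most likely to fail

Step 11 (ring-closing metathesis). The ruthenium carbene formed at the C5 vinyl group may be consumed by intermolecular metathesis, or may decompose before it engages the hindered 1,1-disubstituted C4 alkene, so that oligomers form in place of the bicycle. The fallback is a relay ring-closing metathesis that sets out from 20 and comes back to the route at 24. Appel bromination (CBr4, PPh3) of (3E)-3-methyl-5-(prop-2-en-1-yloxy)pent-3-en-1-ol gives relay bromide F1. Mg in THF turns it into relay Grignard reagent F2, which adds to Weinreb amide 20 to give relay ketone F3. With the second-generation Hoveyda–Grubbs catalyst the carbene loads at the unhindered allyl ether, expels 2,5-dihydrofuran and is thereby placed on C4. Closure onto the C5 vinyl group then forms the C4=C5 bond and gives 24.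

Step 9 (Shi epoxidation and cyclisation). Oxygen transfer may be slow at the hindered C7=C8 bond or may go to the wrong face in a mismatched pairing with the C6 silyloxy centre, so that the dioxirane attacks the 1,1-disubstituted C11=C13 bond instead. The fallback replaces reagent-controlled dioxirane transfer by a hydroxyl-directed, ligand-controlled epoxidation; it sets out from 17 and comes back at 19 and so at 20. Hf(Ot-Bu)4 with a chiral C2-symmetric bis-hydroxamic acid ligand and cumene hydroperoxide binds the tertiary homoallylic C10 hydroxyl and should deliver oxygen only to the C7=C8 bond, with the ligand antipode fixing the face. CSA then cyclises 19 to 20 as before. No new compound arises.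

Step 14 (directed epoxidation). The bridged ring may not reach the conformer in which the vanadium-bound C6 alkoxide lies over the alkene, so that oxygen is delivered slowly, to the other face, or to the homoallylic C11=C13 bond. The fallback builds the oxirane after the lactone by way of a bromohydrin; it sets out from 27 and comes back at 33. Bu4NF/AcOH gives alkene diol F4, and TEMPO/PhI(OAc)2 closes alkene lactone F5. N-Bromosuccinimide in aqueous THF should form the bromonium ion on the open outer face, and water opens it at the tertiary C4 from the inner face to give bromohydrin F6. K2CO3 in acetone then closes the oxirane with inversion at C5, which puts the oxygen on the face syn to the C6 oxygen and gives 33.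

Further compounds
F1 | step 11 | (3E)-1-bromo-3-methyl-5-(prop-2-en-1-yloxy)pent-3-ene | C=CCOC/C=C(C)/CCBr
F2 | step 11 | [(3E)-3-methyl-5-(prop-2-en-1-yloxy)pent-3-en-1-yl]magnesium bromide | C=CCOC/C=C(C)/CC[Mg]Br
F3 | step 11 | relay ketone: 23 with the C4 methylene carbon carrying a CH2–O–allyl group (E) | C=C[C@@H](O[Si](CC)(CC)CC)[C@@]1(C(=C)CO[Si](C)(C)C(C)(C)C)O[C@](C)(C[C@@H]1O)C(=O)CC/C(C)=C/COCC=C
F0 | step 9 | none | none
F4 | step 14 | alkene diol: 27 with a free C12 hydroxyl | C=C(C)C(=O)O[C@H]1C[C@@]2(C)O[C@]1(C(=C)CO)[C@H](O)/C=C(C)\CCC2=O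
F5 | step 14 | alkene lactone: target with a Z C4=C5 double bond in place of the oxirane | C=C(C)C(=O)O[C@H]1C[C@@]2(C)O[C@@]13C(=C)C(=O)O[C@@H]3/C=C(C)\CCC2=O
F6 | step 14 | bromohydrin: F5 with C4 hydroxyl and C5 bromide added anti | C=C(C)C(=O)O[C@H]1C[C@@]2(C)O[C@@]13C(=C)C(=O)O[C@@H]3[C@@H](Br)[C@](C)(O)CCC2=O
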